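The millimole of X per litre of starting volume was my unit for this flask: each X starts one chain, and chains begun are what the average divides by.

Q 0.47 M (fed, over 2.5 s); Z 4.70 mM; X 0.94 mM; time 30 s; the fed solution adds 0.50 times the starting volume

    G + Z → G.Z (k1 = 6.3 L mol⁻¹ s⁻¹)
    Q + G → D + G, rate k2*[G]*[Q] (k2 = 84 L mol⁻¹ s⁻¹)
    Q + X → G + D (k3 = 9.6 L mol⁻¹ s⁻¹)

- charges are per starting volume, the dose included; the dosed solution carries all of it
- the average divides the monomer in chains by the number of chains begun, living and dead together
- run time (flask): 30 s

- average number of monomer units in a chain (chains begun, living or dead) at 30 s
- part of the Q that has reacted at 30 s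

X was my limiting reagent, 0.94 mM against 4.70 mM of Z and 0.47 M of Q. First entry: Q climbed towards its diluted level during the feed, and at half that level X would have a half-life of 0.461 s, shorter than the 2.5 s feed, so I booked the charge of X as living ends G when the feed closed. Second entry: I held Z at its diluted 3.13 mM, which made the loss of ends pseudo-first-order. Over the remaining 27.5 s, I reckoned that 58.1 % stayed alive. Per litre of starting volume, that was 0.546 mM living and 0.394 mM dead as G.Z, and the books closed at 0.94 mM.

Each dead end cost one Z, leaving 91.6 % of it. I then worked with fractions left. The same ends consume Q and Z, so once the feed is over the logarithm of Q's fraction falls faster than Z's by the selectivity factor, the rate constant of an end with Q over its rate constant with Z, 13.3. The feed was short beside the 23 s half-life of G by the step to G.Z with Z as charged, so I ignored it in this reckoning. Raising Z's fraction to that power left 31.1 % of Q, which gave 68.9 % reacted and 344 units per chain.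

The forecast gave 341 and 68.1 %, using the same power: “Q falls by the 84/6.3 power of Z's fall”. My conversion stood slightly higher.

The simulation gave 341 and 68.3 %.

At 30.0 s in this flask, Q had a shorter half-life by the step into chains, 23 s, than Z had by the step to G.Z, 5.1 min; their ratio of 13.3 is the selectivity factor 13.3 itself, not a second test of it. At that time less of the charged Q was left than of the charged Z, 32 % against 92 %.

In the neighbour flask with 1.60 mM of X, the same living share gave 0.670 mM of dead ends, 85.7 % of Z left, and so 12.9 % of Q left, or 87.1 % reacted. The simulation of that flask gave 86.0 %.

(The constants come from no measurement; no experiment stands behind them.)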